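**Retrosynthetic overview**

1. Ring A is the 3-hydroxyphenyl ring, ring B the para-phenylene, ring C the 1,3,4-trisubstituted ring carrying the diaryl ether oxygen and one free OH, and ring D the 2,3-dihydroxyphenyl (catechol) ring. The strategy rests on the CH2–CH2 bridge between ring C and ring D, a two-carbon unit flanked by two aryl carbons, and on the 1,2,3-pattern of ring D, which is that of ortho-lithiated veratrole.
2. Target 18 ⇐ tetramethyl ether 17 ⇐ benzylic boronate 16 (C–B to C–H) ⇐ both aryl–carbon bonds of the C/D bridge cut at once: ring C triflate 11 + vinylboronic ester 13 + aryllithium 14.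
3. Triflate 11 ⇐ phenol 10 ⇐ aldehyde 8 (Baeyer–Villiger) ⇐ Ullmann C–O bond between ring B phenol 6 and bromoaldehyde 7.
4. Phenol 6 ⇐ Wittig olefination and hydrogenation joining rings A and B (1 + 3).
5. No ring is formed: all four benzene rings are purchased and joined in the order A–B bridge, B–O–C ether, C–D bridge.

Key step: step 7

Assumption: the target is achiral, and the configuration at the boron-bearing carbon of 16 is left unspecified because boron is replaced by hydrogen in step 8. 4-(Benzyloxy)benzaldehyde is used so that the Wittig reaction does not have to run on a phenoxide; the benzyl group falls off in the hydrogenation that saturates the alkene.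

**Route**

Step 1
Reactants: 1 3-methoxybenzyl chloride
Product: 2 (3-methoxybenzyl)triphenylphosphonium chloride
Conditions: PPh3, toluene, reflux
Reagents that add atoms: triphenylphosphine, c1ccc(cc1)P(c1ccccc1)c1ccccc1
Why: SN2 quaternisation of triphenylphosphine by a primary benzylic chloride should give the crystalline phosphonium salt.

Step 2
Reactants: 2 (3-methoxybenzyl)triphenylphosphonium chloride; 3 4-(benzyloxy)benzaldehyde
Product: 5 1-(benzyloxy)-4-[2-(3-methoxyphenyl)ethenyl]benzene (E/Z mixture), via phosphonium ylide 4 (not isolated)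
Conditions: KOtBu, THF, 0 °C; then 3, 0 °C → rt
Reagents that add atoms: none
Why: Wittig olefination of an aromatic aldehyde with a semi-stabilised benzylic ylide should give the stilbene, whose E/Z ratio is irrelevant because the double bond is hydrogenated next.

Step 3
Reactants: 5 1-(benzyloxy)-4-[2-(3-methoxyphenyl)ethenyl]benzene
Product: 6 4-[2-(3-methoxyphenyl)ethyl]phenol
Conditions: H2 (1 atm), 10% Pd/C, EtOAc–EtOH, rt
Reagents that add atoms: none
Why: Catalytic hydrogenation over Pd/C should saturate the stilbene double bond and hydrogenolyse the benzyl ether in the same operation, leaving the methyl ether untouched.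

Step 4
Reactants: 6 4-[2-(3-methoxyphenyl)ethyl]phenol; 7 3-bromo-4-methoxybenzaldehyde
Product: 8 4-methoxy-3-{4-[2-(3-methoxyphenyl)ethyl]phenoxy}benzaldehyde
Conditions: CuI (cat.), N,N-dimethylglycine hydrochloride (cat.), Cs2CO3, 1,4-dioxane, 100 °C, Ar
Reagents that add atoms: none
Why: Ligand-accelerated Ullmann diaryl ether synthesis should join the phenoxide to the aryl bromide, a coupling well established for ortho-alkoxy bromobenzaldehydes, and the aldehyde has no enolisable position.

Step 5
Reactants: 8 4-methoxy-3-{4-[2-(3-methoxyphenyl)ethyl]phenoxy}benzaldehyde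
Product: 10 4-methoxy-3-{4-[2-(3-methoxyphenyl)ethyl]phenoxy}phenol, via aryl formate 9 (not isolated)
Conditions: mCPBA, CH2Cl2, rt; then K2CO3 (cat.), MeOH, rt
Reagents that add atoms: 3-chloroperoxybenzoic acid (mCPBA), O=C(OO)c1cccc(Cl)c1
Why: In the Baeyer–Villiger oxidation the aryl group para to the methoxy donor should migrate in preference to hydrogen, giving the aryl formate, which mild methanolysis converts into the phenol.

Step 6
Reactants: 10 4-methoxy-3-{4-[2-(3-methoxyphenyl)ethyl]phenoxy}phenol
Product: 11 4-methoxy-3-{4-[2-(3-methoxyphenyl)ethyl]phenoxy}phenyl trifluoromethanesulfonate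
Conditions: Tf2O, pyridine, CH2Cl2, 0 °C
Reagents that add atoms: trifluoromethanesulfonic anhydride, O=S(=O)(OS(=O)(=O)C(F)(F)F)C(F)(F)F
Why: O-sulfonylation of the only free phenol with triflic anhydride and pyridine should give the aryl triflate, the halide-free electrophile the key step needs.

Step 7
Reactants: 11 4-methoxy-3-{4-[2-(3-methoxyphenyl)ethyl]phenoxy}phenyl trifluoromethanesulfonate; 12 veratrole (1,2-dimethoxybenzene); 13 vinylboronic acid pinacol ester (2-ethenyl-4,4,5,5-tetramethyl-1,3,2-dioxaborolane)
Product: 16 2-[1-(2,3-dimethoxyphenyl)-2-(4-methoxy-3-{4-[2-(3-methoxyphenyl)ethyl]phenoxy}phenyl)ethyl]-4,4,5,5-tetramethyl-1,3,2-dioxaborolane (configuration at the boron-bearing carbon not specified), via 2,3-dimethoxyphenyllithium 14 (not isolated), via lithium vinylboronate complex 15 (not isolated)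
Conditions: 12 (slight excess), n-BuLi, THF, 0 °C → rt; then 13, 0 °C → rt; then 11, Pd(OAc)2 (cat.), MandyPhos ligand [1,1'-bis{bis(4-methoxy-3,5-dimethylphenyl)phosphino}-2,2'-bis(α-dimethylaminobenzyl)ferrocene, either enantiomer] (cat.), THF, 60 °C
Reagents that add atoms: n-butyllithium, [Li]CCCC (supplies only the lithium of intermediates 14 and 15; no atom of it remains in 16)
Why: Directed ortho-lithiation of veratrole gives a lithium-halide-free aryllithium 14, which adds to the boron of 13 to form the tetracoordinate vinylboronate 15 before any triflate is present. Zerovalent palladium, formed in situ from Pd(OAc)2 and the bisphosphine, inserts into the C–O bond of triflate 11 to give a cationic arylpalladium complex (divalent palladium) that binds the vinyl group of 15 and triggers a 1,2-shift of the 2,3-dimethoxyphenyl group from boron to the adjacent carbon, anti to palladium; reductive elimination then joins ring C to the terminal carbon. The closest known reaction type is the palladium-catalysed conjunctive cross-coupling of aryl(vinyl)boronate complexes with aryl triflates. No ring is closed; the two skeletal bonds formed are ring C–CH2 and CH–ring D. The one new stereocentre, the boron-bearing benzylic carbon, is set by the ligand-controlled face of alkene binding, but no control is needed because it is erased in step 8. The step needs the metallate shift to outrun direct Suzuki-type transfer of vinyl or aryl from boron, which the non-coordinating triflate counter-ion, the halide-free aryllithium, the wide-bite-angle ferrocenyl bisphosphine and the electron-rich migrating group should secure, while regiochemistry is intrinsic because migration can only end at the boron-bearing carbon.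

Step 8
Reactants: 16 2-[1-(2,3-dimethoxyphenyl)-2-(4-methoxy-3-{4-[2-(3-methoxyphenyl)ethyl]phenoxy}phenyl)ethyl]-4,4,5,5-tetramethyl-1,3,2-dioxaborolane
Product: 17 4-[2-(2,3-dimethoxyphenyl)ethyl]-1-methoxy-2-{4-[2-(3-methoxyphenyl)ethyl]phenoxy}benzene
Conditions: Bu4NF·3H2O, toluene, 80–100 °C
Reagents that add atoms: none
Why: Fluoride-promoted protodeboronation of a benzylic pinacol boronate should replace boron by hydrogen, fluoride activating boron and the water of hydration protonating the benzylic carbon, which removes the stereocentre.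

Step 9
Reactants: 17 4-[2-(2,3-dimethoxyphenyl)ethyl]-1-methoxy-2-{4-[2-(3-methoxyphenyl)ethyl]phenoxy}benzene
Product: 18 3-[2-(4-hydroxy-3-{4-[2-(3-hydroxyphenyl)ethyl]phenoxy}phenyl)ethyl]benzene-1,2-diol (CNP0185459.0)
Conditions: BBr3 (excess), CH2Cl2, −78 °C → rt; then H2O, 0 °C
Reagents that add atoms: none
Why: Lewis-acid demethylation with BBr3 should cleave all four aryl methyl ethers by bromide attack on the O-methyl carbons, while the diaryl ether, which offers no sp3 carbon for attack, stays intact.

**Compound list**

1 | 3-methoxybenzyl chloride | COc1cccc(CCl)c1 | starting material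
2 | (3-methoxybenzyl)triphenylphosphonium chloride | COc1cccc(C[P+](c2ccccc2)(c2ccccc2)c2ccccc2)c1.[Cl-] | intermediate
3 | 4-(benzyloxy)benzaldehyde | O=Cc1ccc(OCc2ccccc2)cc1 | starting material
4 | (3-methoxybenzylidene)triphenylphosphorane (ylide) | COc1cccc(C=P(c2ccccc2)(c2ccccc2)c2ccccc2)c1 | intermediate
5 | 1-(benzyloxy)-4-[2-(3-methoxyphenyl)ethenyl]benzene (E/Z mixture) | COc1cccc(C=Cc2ccc(OCc3ccccc3)cc2)c1 | intermediate
6 | 4-[2-(3-methoxyphenyl)ethyl]phenol | COc1cccc(CCc2ccc(O)cc2)c1 | intermediate
7 | 3-bromo-4-methoxybenzaldehyde | COc1ccc(C=O)cc1Br | starting material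
8 | 4-methoxy-3-{4-[2-(3-methoxyphenyl)ethyl]phenoxy}benzaldehyde | COc1cccc(CCc2ccc(Oc3cc(C=O)ccc3OC)cc2)c1 | intermediate
9 | 4-methoxy-3-{4-[2-(3-methoxyphenyl)ethyl]phenoxy}phenyl formate | COc1cccc(CCc2ccc(Oc3cc(OC=O)ccc3OC)cc2)c1 | intermediate
10 | 4-methoxy-3-{4-[2-(3-methoxyphenyl)ethyl]phenoxy}phenol | COc1cccc(CCc2ccc(Oc3cc(O)ccc3OC)cc2)c1 | intermediate
11 | 4-methoxy-3-{4-[2-(3-methoxyphenyl)ethyl]phenoxy}phenyl trifluoromethanesulfonate | COc1cccc(CCc2ccc(Oc3cc(OS(=O)(=O)C(F)(F)F)ccc3OC)cc2)c1 | intermediate
12 | veratrole (1,2-dimethoxybenzene) | COc1ccccc1OC | starting material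
13 | vinylboronic acid pinacol ester | C=CB1OC(C)(C)C(C)(C)O1 | starting material
14 | 2,3-dimethoxyphenyllithium | [Li]c1cccc(OC)c1OC | intermediate
15 | lithium (2,3-dimethoxyphenyl)(ethenyl)(pinacolato)borate | [Li+].C=C[B-]1(OC(C)(C)C(C)(C)O1)c1cccc(OC)c1OC | intermediate
16 | 2-[1-(2,3-dimethoxyphenyl)-2-(4-methoxy-3-{4-[2-(3-methoxyphenyl)ethyl]phenoxy}phenyl)ethyl]-4,4,5,5-tetramethyl-1,3,2-dioxaborolane (benzylic configuration unspecified) | COc1cccc(CCc2ccc(Oc3cc(CC(B4OC(C)(C)C(C)(C)O4)c4cccc(OC)c4OC)ccc3OC)cc2)c1 | intermediate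
17 | 4-[2-(2,3-dimethoxyphenyl)ethyl]-1-methoxy-2-{4-[2-(3-methoxyphenyl)ethyl]phenoxy}benzene | COc1cccc(CCc2ccc(Oc3cc(CCc4cccc(OC)c4OC)ccc3OC)cc2)c1 | intermediate
18 | 3-[2-(4-hydroxy-3-{4-[2-(3-hydroxyphenyl)ethyl]phenoxy}phenyl)ethyl]benzene-1,2-diol | Oc1cccc(CCc2ccc(Oc3cc(CCc4cccc(O)c4O)ccc3O)cc2)c1 | target

**Step count and risk**

Total step count: 9. Longest linear sequence: 9 steps (1 → 18); veratrole 12 and the vinylboronic ester 13 enter directly at step 7.

Steps most likely to fail:

Step 7. Direct Suzuki-type transfer of the vinyl or aryl group from boron to palladium may compete with the metallate shift. The ortho-methoxy-substituted aryl group may migrate sluggishly. Incomplete ortho-lithiation would leave n-BuLi, which would form a butylboronate and transfer butyl. Fallback: setting out from triflate 11, Suzuki–Miyaura vinylation with 13 (Pd(dppf)Cl2, K3PO4, dioxane–H2O, 80 °C) should give 4-ethenyl-1-methoxy-2-{4-[2-(3-methoxyphenyl)ethyl]phenoxy}benzene F1. Anti-Markovnikov hydroboration with 9-borabicyclo[3.3.1]nonane (THF, rt) should give the B-alkyl-9-borabicyclononane F2, which, without isolation, would undergo B-alkyl Suzuki coupling with commercial 1-bromo-2,3-dimethoxybenzene (COc1cccc(Br)c1OC; Pd(dppf)Cl2, K3PO4, THF–DMF–H2O, 60 °C). This comes back to the route at 17, bypassing 16 and step 8.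

Step 8. Protonolysis of the C–B bond of a secondary benzylic boronate may be slow or incomplete, and adventitious oxygen may oxidise it competitively. Fallback: setting out from 16, oxidation (NaOH, H2O2, THF, 0 °C) should give the secondary benzylic alcohol 1-(2,3-dimethoxyphenyl)-2-(4-methoxy-3-{4-[2-(3-methoxyphenyl)ethyl]phenoxy}phenyl)ethanol F3. Ionic deoxygenation (Et3SiH, CF3CO2H, CH2Cl2, 0 °C → rt) through the benzylic cation stabilised by the ortho-methoxy group should then deliver the methylene, coming back to the route at 17.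

Step 4. Oxidative addition at the bromide flanked by the ortho-methoxy group may be slow, allowing hydrodebromination or base-induced degradation of the aldehyde at the temperature required. Fallback: setting out from phenol 6, an oxidative Chan–Lam–Evans coupling with commercial (5-formyl-2-methoxyphenyl)boronic acid (COc1ccc(C=O)cc1B(O)O; Cu(OAc)2, pyridine, 4 Å molecular sieves, CH2Cl2, air, rt) should form the same C–O bond at room temperature, coming back to the route at 8 with no new intermediate.

**Further compounds**

F1 | step 7 | 4-ethenyl-1-methoxy-2-{4-[2-(3-methoxyphenyl)ethyl]phenoxy}benzene | COc1cccc(CCc2ccc(Oc3cc(C=C)ccc3OC)cc2)c1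
F2 | step 7 | 9-[2-(4-methoxy-3-{4-[2-(3-methoxyphenyl)ethyl]phenoxy}phenyl)ethyl]-9-borabicyclo[3.3.1]nonane | COc1cccc(CCc2ccc(Oc3cc(CCB4C5CCCC4CCC5)ccc3OC)cc2)c1
F3 | step 8 | 1-(2,3-dimethoxyphenyl)-2-(4-methoxy-3-{4-[2-(3-methoxyphenyl)ethyl]phenoxy}phenyl)ethanol (configuration unspecified) | COc1cccc(CCc2ccc(Oc3cc(CC(O)c4cccc(OC)c4OC)ccc3OC)cc2)c1
F0 | step 4 | none | none
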